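**Assumptions:** The SMILES contains no sp3 stereocenters. The only stereo-element is the side-chain alkene, and C/C(=C\C…)CO puts CH3 cis to CH2Ar, so CH2OH is trans to CH2Ar. That is the (E)-4-hydroxy-3-methylbut-2-enyl group, so the target is 6-[(E)-4-hydroxy-3-methylbut-2-enyl]genistein (5,7,4'-trihydroxy-isoflavone core).

## Retrosynthesis
1. The final step removes the two aryl MOM groups, so the last bond changes are protecting-group cleavage only.
2. The (E)-allylic alcohol comes from a Luche reduction of the (E)-2-methyl-enal, which comes from cross-metathesis of a 6-allyl group with methacrolein.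
3. The 6-allyl group comes from a 5-O-allyl Claisen rearrangement. C4a is blocked, so the only ortho site is C6, which removes the C6/C8 regiochemistry problem.
4. The isoflavone (chromone) ring system is not built. Genistein already has it, so no rings are formed. 7,4'-Di-O-MOM protection leaves only the chelated 5-OH free for allylation.

## Route

**Step 1**
Reactants: 1 (genistein), 2 (chloromethyl methyl ether)
Product: 3 (7,4'-bis-O-MOM-genistein)
Conditions: MOMCl (2.3 equiv), K2CO3, DMF, 0 °C → rt
Reagents that add atoms: MOMCl, COCCl
Why: The 7-OH and 4'-OH are the more acidic and accessible phenols, whereas the 5-OH is locked by a hydrogen bond to C4=O, so Williamson-type O-alkylation gives the 7,4'-bis-MOM ether selectively.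

**Step 2**
Reactants: 3, 4 (allyl bromide)
Product: 5 (5-O-allyl-7,4'-bis-O-MOM-genistein)
Conditions: allyl bromide (3 equiv), K2CO3, DMF, 70 °C
Reagents that add atoms: allyl bromide, C=CCBr
Why: Excess allyl bromide and heat alkylate the chelated 5-OH, the only free phenol, by Williamson etherification.

**Step 3**
Reactants: 5
Product: 6 (6-allyl-5-hydroxy-7,4'-bis-O-MOM-isoflavone)
Conditions: PhNEt2, 190 °C, sealed tube (or microwave), 1 h
Reagents that add atoms: none
Why: The aromatic Claisen [3,3] rearrangement can only go to C6, because C4a is substituted, and tautomerization restores the chelated 5-OH. MOM ethers and the chromone survive neutral thermolysis.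

**Step 4**
Reactants: 6, 7 (methacrolein)
Product: 8 ((E)-enal, 6-[(E)-3-methyl-4-oxobut-2-enyl] compound)
Conditions: methacrolein (5 equiv), Grubbs II (5 mol %), 1,4-benzoquinone (10 mol %), CH2Cl2, 40 °C
Reagents that add atoms: methacrolein, CC(=C)C=O
Why: Olefin cross-metathesis of the terminal allyl group with the electron-poor 1,1-disubstituted enal gives the trisubstituted enal under thermodynamic control. The CHO ends up trans to CH2Ar, which is the E geometry needed. Benzoquinone suppresses Ru–H isomerization of the allyl group.

**Step 5**
Reactants: 8
Product: 9 (allylic alcohol, bis-MOM, E)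
Conditions: NaBH4, CeCl3·7H2O, MeOH/CH2Cl2, −20 °C
Reagents that add atoms: none (only hydride is delivered)
Why: Luche 1,2-reduction takes the aldehyde chemoselectively. The H-bonded chromone C4=O and the C2=C3 enone are much less electrophilic, and the alkene geometry is untouched.

**Step 6**
Reactants: 9
Product: 10 (target)
Conditions: 3 M HCl (aq), THF/MeOH 1:1, 40 °C, 2–4 h
Reagents that add atoms: none
Why: Acid hydrolysis cleaves the two aryl MOM acetals, liberating the 7-OH and 4'-OH. The primary allylic alcohol and the E-alkene are tolerated under these mild conditions, and no stereocenters exist to scramble.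

## Final check
- The product has a 4H-chromen-4-one ring with 5-OH, 7-OH and 3-(4-hydroxyphenyl), and C6 carries CH2–CH=C(CH3)–CH2OH with E geometry. This matches the target SMILES.
- Atom bookkeeping:
  - C15H10O5 → C19H18O7 (two MOM groups) → C22H22O7 (allyl) → isomer (Claisen).
  - Cross-metathesis exchanges CH2=CH2 for the methacrolein fragment.
  - Reduction adds 2 H.
  - Deprotection removes two CH2OCH2 units, giving C20H18O6 for the target.
- The alkene geometry is set in step 4 and preserved in steps 5 and 6.

## Compound list
1 | genistein | O=c1c(-c2ccc(O)cc2)coc2cc(O)cc(O)c12 | starting material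
2 | chloromethyl methyl ether (MOMCl) | COCCl | reagent
3 | 7,4'-bis-O-MOM-genistein | COCOc1ccc(cc1)-c1coc2cc(OCOC)cc(O)c2c1=O | intermediate
4 | allyl bromide | C=CCBr | reagent
5 | 5-O-allyl-7,4'-bis-O-MOM-genistein | C=CCOc1cc(OCOC)cc2occ(-c3ccc(OCOC)cc3)c(=O)c12 | intermediate
6 | 6-allyl-5-hydroxy-7,4'-bis-O-MOM-isoflavone | C=CCc1c(OCOC)cc2occ(-c3ccc(OCOC)cc3)c(=O)c2c1O | intermediate
7 | methacrolein | CC(=C)C=O | reagent
8 | (E)-enal: 6-[(E)-3-methyl-4-oxobut-2-en-1-yl]-5-hydroxy-7,4'-bis-O-MOM-isoflavone | C/C(=C\Cc1c(OCOC)cc2occ(-c3ccc(OCOC)cc3)c(=O)c2c1O)C=O | intermediate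
9 | (E)-allylic alcohol, bis-MOM | C/C(=C\Cc1c(OCOC)cc2occ(-c3ccc(OCOC)cc3)c(=O)c2c1O)CO | intermediate
10 | 6-[(E)-4-hydroxy-3-methylbut-2-enyl]genistein | C/C(=C\Cc1c(O)cc2occ(-c3ccc(O)cc3)c(=O)c2c1O)CO | target

**Total steps:** 6. **Longest linear sequence:** 6 steps, starting from genistein.

## Three steps most likely to fail
1. **Step 4 (cross-metathesis).**
   - Risks: Ru-hydride isomerization of the allyl group, and modest yield or E/Z control with the ortho-phenol.
   - Fallback (different approach): cleave the allyl group with OsO4/NaIO4 to the arylacetaldehyde, then do a Wittig with Ph3P=C(CH3)CHO, which is E-selective, to give enal 8.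
2. **Steps 2–3 (chelated 5-OH allylation, then thermal Claisen).**
   - Risks: sluggish 5-O-alkylation, and decomposition or chromene formation at 190 °C.
   - Fallback (different approach): iodinate 5-hydroxy-7,4'-bis-MOM-isoflavone at C6 (NIS, separating any 8-iodo isomer), then do a Stille coupling with allyltributyltin to give 6.
3. **Step 6 (acidic MOM removal in the presence of a primary allylic alcohol).**
   - Risks: ionization, ether formation or alkene isomerization.
   - Fallback (different approach): acetylate the allylic OH first, then cleave the MOM groups with ZnBr2/n-PrSH or TMSBr, then remove the acetate with K2CO3/MeOH. Alternatively, use 7,4'-bis-PMB protection from the start and remove it with TFA/anisole at 0 °C.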